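Retrosynthesis: the central Ar–CH2–Ar bridge is cut last (ortho-quinone methide of one half plus the phenoxide carbon of the other). Each benzophenone is then cut in its outer ring at C1'–C2' and C5'–C6' to one aryl propynyl ketone and a ketene-acetal diene, and the ynone is cut at aryl–CO.
Enabling feature: each outer ring carries the ketone carbon at C1', an oxygen at C2' (OMe in the right half, OH in the left), OH at C4' and CH3 at C6'. This is the pattern left when a 1,1-dimethoxy-3-silyloxybutadiene adds across an aryl 1-propynyl ketone and loses methanol.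
Forward: 5-methoxyresorcinol (ring A) is MOM-protected, lithiated between the two acetal oxygens and acylated to the ynone; one Diels–Alder benzannulation builds ring B. Benzylation at O4' and MOM removal give the right half.
The left half comes from the same compound: with the ring A phenols masked as pivalates only the 2'-OMe can chelate BCl3, so it alone is cleaved; benzylation and ester removal follow.
Union: the Mannich base of the left half is quaternised, and its quinone methide is trapped by the right half; hydrogenolysis of three benzyl ethers ends the route.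
Stereochemistry: the target has no stereocentre, so nothing has to be set.

Key step: step 7

Remark: ring A is the inner phloroglucinol-derived ring (ketone at C1) and ring B the outer orcinol-type ring (primed locants). The silyloxydiene is prepared because its commercial supply is not assumed.

Step 1
Reactants: 1 5-methoxyresorcinol
Product: 2 1-methoxy-3,5-bis(methoxymethoxy)benzene
Conditions: MOMCl (2.5 equiv), i-Pr2NEt (3 equiv), CH2Cl2, 0 °C to rt
Reagents that add atoms: chloromethyl methyl ether, COCCl
Why: Williamson-type O-alkylation of both phenols with the chloromethyl ether under amine base should install the two acetal groups that later direct metalation to the carbon between them.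

Step 2
Reactants: 3 but-2-ynoic acid
Product: 4 N-methoxy-N-methylbut-2-ynamide
Conditions: MeNHOMe·HCl, DCC, Et3N, DMAP (cat.), CH2Cl2, 0 °C to rt
Reagents that add atoms: N,O-dimethylhydroxylamine hydrochloride, CNOC.Cl
Why: Carbodiimide-mediated amide coupling of the acid with the hydroxylamine freed by Et3N should give the N-methoxy-N-methylamide without touching the triple bond.

Step 3
Reactants: 2 1-methoxy-3,5-bis(methoxymethoxy)benzene; 4 N-methoxy-N-methylbut-2-ynamide
Product: 7 1-[4-methoxy-2,6-bis(methoxymethoxy)phenyl]but-2-yn-1-one, via aryllithium 5 (not isolated), via lithium hemiaminalate 6 (not isolated)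
Conditions: n-BuLi (1.1 equiv), THF, 0 °C; then 4, −78 °C; inverse quench into cold 1 M HCl
Reagents that add atoms: none
Why: Directed ortho-metalation places lithium on the ring carbon flanked by both OMOM groups, and the Weinreb ketone synthesis then stops at the chelated tetrahedral adduct 6, so the ynone appears only on the acidic quench and over-addition is excluded.

Step 4
Reactants: 8 acetyl chloride; 9 1,1-dichloroethene
Product: 11 4,4-dichlorobut-3-en-2-one, via 4,4,4-trichlorobutan-2-one 10 (not isolated)
Conditions: AlCl3 (1.1 equiv), CH2Cl2, 0 °C to rt; ice water; steam distillation (loss of HCl)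
Reagents that add atoms: none
Why: Friedel–Crafts-type acylation of the alkene, in which the acylium ion adds to the CH2 terminus and the chlorine-stabilised cation captures chloride; the trichloromethyl ketone 10 then loses HCl to the conjugated dichlorovinyl ketone.

Step 5
Reactants: 11 4,4-dichlorobut-3-en-2-one
Product: 13 4,4-dimethoxybut-3-en-2-one, via 4-chloro-4-methoxybut-3-en-2-one 12 (not isolated)
Conditions: NaOMe (2.1 equiv), MeOH, −10 °C to rt; distillation
Reagents that add atoms: sodium methoxide, C[O-].[Na+]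
Why: Two successive conjugate addition–elimination (vinylogous acyl substitution) reactions of methoxide at the β-carbon should replace both vinylic chlorides.

Step 6
Reactants: 13 4,4-dimethoxybut-3-en-2-one
Product: 15 1,1-dimethoxy-3-(trimethylsilyloxy)buta-1,3-diene, via lithium dienolate 14 (not isolated)
Conditions: LiN(i-Pr)2 (1.05 equiv), THF, −78 °C; Me3SiCl, −78 to 0 °C; distillation
Reagents that add atoms: chlorotrimethylsilane, C[Si](C)(C)Cl
Why: Kinetic deprotonation of the only enolisable position (the acetyl CH3) followed by O-silylation is a standard silyl enol ether formation and delivers the 2-silyloxydiene.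

Step 7
Reactants: 7 1-[4-methoxy-2,6-bis(methoxymethoxy)phenyl]but-2-yn-1-one; 15 1,1-dimethoxy-3-(trimethylsilyloxy)buta-1,3-diene
Product: 18 (4-hydroxy-2-methoxy-6-methylphenyl)[4-methoxy-2,6-bis(methoxymethoxy)phenyl]methanone, via cyclohexadiene cycloadduct 16 (not isolated), via aryl trimethylsilyl ether 17 (not isolated)
Conditions: 15 (2.5 equiv), toluene, 100 °C (sealed); then 0.1 M HCl, THF, 0 °C, brief
Reagents that add atoms: none
Why: The electron-rich diene and the ynone should combine in a polarised, asynchronous [4+2] cycloaddition in which the unsubstituted C4 terminus of 15 (made nucleophilic by both the ketene-acetal and the silyloxy oxygens) bonds to the methyl-bearing β-carbon of 7 and the acetal carbon C1 bonds to the α-carbon. The closest known reaction type is the Diels–Alder benzannulation of 1,1-dialkoxy-3-silyloxybutadienes with alkynyl esters and ketones, which gives resorcinol monoethers. The six-membered ring B is closed intermolecularly by the cycloaddition itself, which forms both new bonds (C1'–C2' and C5'–C6'); the 1,4-cyclohexadiene 16 then aromatises by 1,4-elimination of methanol from the ketal carbon to 17, whose silyl ether is hydrolysed in the cold acidic work-up. No stereocentre is formed or needed. The step needs one regiochemistry only, and the matched push–pull polarisation of the partners secures it, placing OMe ortho and OH para to the ketone with CH3 in the other ortho position; the twisted 2,6-dioxygenated aryl group leaves the triple bond unhindered, and the MOM acetals should tolerate the neutral thermal conditions and the short contact with cold dilute acid.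

Step 8
Reactants: 18 (4-hydroxy-2-methoxy-6-methylphenyl)[4-methoxy-2,6-bis(methoxymethoxy)phenyl]methanone
Product: 19 [4-(benzyloxy)-2-methoxy-6-methylphenyl][4-methoxy-2,6-bis(methoxymethoxy)phenyl]methanone
Conditions: BnBr (1.2 equiv), K2CO3, DMF, rt
Reagents that add atoms: benzyl bromide, BrCc1ccccc1
Why: Williamson ether synthesis on the single free phenol, acidified by the para ketone, should benzylate O4' and remove the only phenoxide site of ring B.

Step 9
Reactants: 19 [4-(benzyloxy)-2-methoxy-6-methylphenyl][4-methoxy-2,6-bis(methoxymethoxy)phenyl]methanone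
Product: 20 [4-(benzyloxy)-2-methoxy-6-methylphenyl](2,6-dihydroxy-4-methoxyphenyl)methanone
Conditions: HCl (3 M in MeOH), 45 °C
Reagents that add atoms: none
Why: Acid-catalysed acetal exchange with methanol should cleave both aryl MOM ethers while the benzyl and methyl ethers stay, leaving ring A as the only phenolic ring.

Step 10
Reactants: 20 [4-(benzyloxy)-2-methoxy-6-methylphenyl](2,6-dihydroxy-4-methoxyphenyl)methanone
Product: 21 2-[4-(benzyloxy)-2-methoxy-6-methylbenzoyl]-5-methoxy-1,3-phenylene bis(2,2-dimethylpropanoate)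
Conditions: PivCl (3 equiv), Et3N (4 equiv), DMAP (0.2 equiv), CH2Cl2, 0 °C to rt
Reagents that add atoms: pivaloyl chloride, CC(C)(C)C(Cl)=O
Why: DMAP-catalysed O-acylation of the two hydrogen-bonded ring A phenols; the pivalates ensure that in step 11 no ring A oxygen can form a boron chelate with the ketone.

Step 11
Reactants: 21 2-[4-(benzyloxy)-2-methoxy-6-methylbenzoyl]-5-methoxy-1,3-phenylene bis(2,2-dimethylpropanoate)
Product: 23 2-[4-(benzyloxy)-2-hydroxy-6-methylbenzoyl]-5-methoxy-1,3-phenylene bis(2,2-dimethylpropanoate), via aryloxydichloroborane 22 (not isolated)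
Conditions: BCl3 (1.5 equiv, 1 M in CH2Cl2), CH2Cl2, −78 to −30 °C; ice water
Reagents that add atoms: none
Why: Chelation-directed ether cleavage, in which BCl3 bridges the ketone oxygen and the ortho 2'-OMe and chloride removes the methyl group as CH3Cl, while the non-chelated 4-OMe, the 4'-benzyl ether and the aryl pivalates should survive at low temperature.

Step 12
Reactants: 23 2-[4-(benzyloxy)-2-hydroxy-6-methylbenzoyl]-5-methoxy-1,3-phenylene bis(2,2-dimethylpropanoate)
Product: 24 2-[2,4-bis(benzyloxy)-6-methylbenzoyl]-5-methoxy-1,3-phenylene bis(2,2-dimethylpropanoate)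
Conditions: BnBr (1.5 equiv), K2CO3, DMF, 40 °C
Reagents that add atoms: benzyl bromide, BrCc1ccccc1
Why: Williamson benzylation of the hydrogen-bonded 2'-phenol under mild carbonate conditions, in which the hindered aryl pivalates should neither cleave nor migrate.

Step 13
Reactants: 24 2-[2,4-bis(benzyloxy)-6-methylbenzoyl]-5-methoxy-1,3-phenylene bis(2,2-dimethylpropanoate)
Product: 25 [2,4-bis(benzyloxy)-6-methylphenyl](2,6-dihydroxy-4-methoxyphenyl)methanone
Conditions: NaOMe (2.2 equiv), MeOH–THF, 0 °C to rt; AcOH quench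
Reagents that add atoms: none
Why: Transesterification of the two activated aryl pivalates with methoxide should release the ring A phenols at room temperature, well below the temperatures at which an ortho-phenoxide could displace the 2'-alkoxy group and close a xanthone.

Step 14
Reactants: 25 [2,4-bis(benzyloxy)-6-methylphenyl](2,6-dihydroxy-4-methoxyphenyl)methanone
Product: 26 [2,4-bis(benzyloxy)-6-methylphenyl]{3-[(dimethylamino)methyl]-2,6-dihydroxy-4-methoxyphenyl}methanone
Conditions: CH2=NMe2+ I− (1.0 equiv), Et3N (1.0 equiv), CH2Cl2, 0 °C to rt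
Reagents that add atoms: N,N-dimethylmethyleneiminium iodide, C=[N+](C)C.[I-]
Why: Mannich reaction in which the preformed iminium salt aminomethylates ring A at one of its two equivalent positions between OH and OMe; one equivalent of reagent should hold it at mono-substitution, and ring B has no free phenol to compete.

Step 15
Reactants: 26 [2,4-bis(benzyloxy)-6-methylphenyl]{3-[(dimethylamino)methyl]-2,6-dihydroxy-4-methoxyphenyl}methanone; 20 [4-(benzyloxy)-2-methoxy-6-methylphenyl](2,6-dihydroxy-4-methoxyphenyl)methanone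
Product: 29 {3-[(3-{4-(benzyloxy)-2-methoxy-6-methylbenzoyl}-2,4-dihydroxy-6-methoxyphenyl)methyl]-2,6-dihydroxy-4-methoxyphenyl}[2,4-bis(benzyloxy)-6-methylphenyl]methanone, via trimethylammonium iodide 27 (not isolated), via ortho-quinone methide 28 (not isolated)
Conditions: MeI (5 equiv), THF, rt, then evaporation; slow addition to 20 (3 equiv), K2CO3, MeCN, 0 °C to rt
Reagents that add atoms: none
Why: N-methylation turns the benzylic amine into a leaving group, base-induced 1,4-elimination of trimethylamine gives the ortho-quinone methide 28, and Michael-type C-alkylation by the ring A phenoxide of 20 (in excess, at either of its two equivalent carbons between OH and OMe) should form the unsymmetrical diarylmethane; this is the known cross-coupling of phenolic Mannich bases with phenols.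

Step 16
Reactants: 29 {3-[(3-{4-(benzyloxy)-2-methoxy-6-methylbenzoyl}-2,4-dihydroxy-6-methoxyphenyl)methyl]-2,6-dihydroxy-4-methoxyphenyl}[2,4-bis(benzyloxy)-6-methylphenyl]methanone
Product: 30 {3-[(3-{4-hydroxy-2-methoxy-6-methylbenzoyl}-2,4-dihydroxy-6-methoxyphenyl)methyl]-2,6-dihydroxy-4-methoxyphenyl}(2,4-dihydroxy-6-methylphenyl)methanone
Conditions: H2 (1 atm), 10% Pd/C, EtOAc–MeOH, rt
Reagents that add atoms: none
Why: Catalytic hydrogenolysis of the three aryl benzyl ethers over palladium should leave the hindered, hydrogen-bonded diaryl ketones and the diarylmethane untouched and deliver the target.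

Compound list
1 | 5-methoxyresorcinol | COc1cc(O)cc(O)c1 | starting material
2 | 1-methoxy-3,5-bis(methoxymethoxy)benzene | COCOc1cc(OC)cc(OCOC)c1 | intermediate
3 | but-2-ynoic acid | CC#CC(=O)O | starting material
4 | N-methoxy-N-methylbut-2-ynamide | CC#CC(=O)N(C)OC | intermediate
5 | [4-methoxy-2,6-bis(methoxymethoxy)phenyl]lithium | [Li]c1c(OCOC)cc(OC)cc1OCOC | intermediate (not isolated)
6 | lithium 1-[methoxy(methyl)amino]-1-[4-methoxy-2,6-bis(methoxymethoxy)phenyl]but-2-yn-1-olate (racemic) | CC#CC(O[Li])(N(C)OC)c1c(OCOC)cc(OC)cc1OCOC | intermediate (not isolated)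
7 | 1-[4-methoxy-2,6-bis(methoxymethoxy)phenyl]but-2-yn-1-one | CC#CC(=O)c1c(OCOC)cc(OC)cc1OCOC | intermediate
8 | acetyl chloride | CC(Cl)=O | starting material
9 | 1,1-dichloroethene | C=C(Cl)Cl | starting material
10 | 4,4,4-trichlorobutan-2-one | CC(=O)CC(Cl)(Cl)Cl | intermediate (not isolated)
11 | 4,4-dichlorobut-3-en-2-one | CC(=O)C=C(Cl)Cl | intermediate
12 | 4-chloro-4-methoxybut-3-en-2-one (either geometry) | CC(=O)C=C(Cl)OC | intermediate (not isolated)
13 | 4,4-dimethoxybut-3-en-2-one | CC(=O)C=C(OC)OC | intermediate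
14 | lithium 4,4-dimethoxybuta-1,3-dien-2-olate | [Li]OC(=C)C=C(OC)OC | intermediate (not isolated)
15 | 1,1-dimethoxy-3-(trimethylsilyloxy)buta-1,3-diene | COC(OC)=CC(=C)O[Si](C)(C)C | intermediate
16 | [6,6-dimethoxy-2-methyl-4-(trimethylsilyloxy)cyclohexa-1,4-dien-1-yl][4-methoxy-2,6-bis(methoxymethoxy)phenyl]methanone | COCOc1cc(OC)cc(OCOC)c1C(=O)C1=C(C)CC(O[Si](C)(C)C)=CC1(OC)OC | intermediate (not isolated)
17 | [2-methoxy-6-methyl-4-(trimethylsilyloxy)phenyl][4-methoxy-2,6-bis(methoxymethoxy)phenyl]methanone | COCOc1cc(OC)cc(OCOC)c1C(=O)c1c(C)cc(O[Si](C)(C)C)cc1OC | intermediate (not isolated)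
18 | (4-hydroxy-2-methoxy-6-methylphenyl)[4-methoxy-2,6-bis(methoxymethoxy)phenyl]methanone | COCOc1cc(OC)cc(OCOC)c1C(=O)c1c(C)cc(O)cc1OC | intermediate
19 | [4-(benzyloxy)-2-methoxy-6-methylphenyl][4-methoxy-2,6-bis(methoxymethoxy)phenyl]methanone | COCOc1cc(OC)cc(OCOC)c1C(=O)c1c(C)cc(OCc2ccccc2)cc1OC | intermediate
20 | [4-(benzyloxy)-2-methoxy-6-methylphenyl](2,6-dihydroxy-4-methoxyphenyl)methanone | COc1cc(O)c(C(=O)c2c(C)cc(OCc3ccccc3)cc2OC)c(O)c1 | intermediate
21 | 2-[4-(benzyloxy)-2-methoxy-6-methylbenzoyl]-5-methoxy-1,3-phenylene bis(2,2-dimethylpropanoate) | COc1cc(OC(=O)C(C)(C)C)c(C(=O)c2c(C)cc(OCc3ccccc3)cc2OC)c(OC(=O)C(C)(C)C)c1 | intermediate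
22 | 2-{4-(benzyloxy)-2-[(dichloroboranyl)oxy]-6-methylbenzoyl}-5-methoxy-1,3-phenylene bis(2,2-dimethylpropanoate) | COc1cc(OC(=O)C(C)(C)C)c(C(=O)c2c(C)cc(OCc3ccccc3)cc2OB(Cl)Cl)c(OC(=O)C(C)(C)C)c1 | intermediate (not isolated)
23 | 2-[4-(benzyloxy)-2-hydroxy-6-methylbenzoyl]-5-methoxy-1,3-phenylene bis(2,2-dimethylpropanoate) | COc1cc(OC(=O)C(C)(C)C)c(C(=O)c2c(C)cc(OCc3ccccc3)cc2O)c(OC(=O)C(C)(C)C)c1 | intermediate
24 | 2-[2,4-bis(benzyloxy)-6-methylbenzoyl]-5-methoxy-1,3-phenylene bis(2,2-dimethylpropanoate) | COc1cc(OC(=O)C(C)(C)C)c(C(=O)c2c(C)cc(OCc3ccccc3)cc2OCc2ccccc2)c(OC(=O)C(C)(C)C)c1 | intermediate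
25 | [2,4-bis(benzyloxy)-6-methylphenyl](2,6-dihydroxy-4-methoxyphenyl)methanone | COc1cc(O)c(C(=O)c2c(C)cc(OCc3ccccc3)cc2OCc2ccccc2)c(O)c1 | intermediate
26 | [2,4-bis(benzyloxy)-6-methylphenyl]{3-[(dimethylamino)methyl]-2,6-dihydroxy-4-methoxyphenyl}methanone | COc1cc(O)c(C(=O)c2c(C)cc(OCc3ccccc3)cc2OCc2ccccc2)c(O)c1CN(C)C | intermediate
27 | {3-[2,4-bis(benzyloxy)-6-methylbenzoyl]-2,4-dihydroxy-6-methoxyphenyl}-N,N,N-trimethylmethanaminium iodide | COc1cc(O)c(C(=O)c2c(C)cc(OCc3ccccc3)cc2OCc2ccccc2)c(O)c1C[N+](C)(C)C.[I-] | intermediate (not isolated)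
28 | 2-[2,4-bis(benzyloxy)-6-methylbenzoyl]-3-hydroxy-5-methoxy-6-methylidenecyclohexa-2,4-dien-1-one | COC1=CC(O)=C(C(=O)c2c(C)cc(OCc3ccccc3)cc2OCc2ccccc2)C(=O)C1=C | intermediate (not isolated)
29 | {3-[(3-{4-(benzyloxy)-2-methoxy-6-methylbenzoyl}-2,4-dihydroxy-6-methoxyphenyl)methyl]-2,6-dihydroxy-4-methoxyphenyl}[2,4-bis(benzyloxy)-6-methylphenyl]methanone | COc1cc(O)c(C(=O)c2c(C)cc(OCc3ccccc3)cc2OCc2ccccc2)c(O)c1Cc1c(OC)cc(O)c(C(=O)c2c(C)cc(OCc3ccccc3)cc2OC)c1O | intermediate
30 | {3-[(3-{4-hydroxy-2-methoxy-6-methylbenzoyl}-2,4-dihydroxy-6-methoxyphenyl)methyl]-2,6-dihydroxy-4-methoxyphenyl}(2,4-dihydroxy-6-methylphenyl)methanone (CNP0596095.0) | COc1cc(O)c(C(=O)c2c(C)cc(O)cc2O)c(O)c1Cc1c(OC)cc(O)c(C(=O)c2c(C)cc(O)cc2OC)c1O | target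

Total step count: 16.
Longest linear sequence: 13 steps (steps 4, 5, 6, 7, 8, 9, 10, 11, 12, 13, 14, 15, 16, from acetyl chloride and 1,1-dichloroethene).

Steps most likely to fail

Step 15. The quinone methide 28 may be intercepted by the still unsubstituted second ring A carbon of its own precursor or of the first-formed diarylmethane, so that homo-coupled and oligomeric methylene-bridged material grows at the expense of the cross-dimer. The fallback sets out from 25 and returns to the route at 30. N-Bromosuccinimide (1.0 equiv, CH2Cl2, −40 °C) should block one of the two equivalent ring A positions and give [2,4-bis(benzyloxy)-6-methylphenyl](3-bromo-2,6-dihydroxy-4-methoxyphenyl)methanone F1. The Mannich reaction of step 14 can then occur only at the remaining position and gives [2,4-bis(benzyloxy)-6-methylphenyl]{3-bromo-5-[(dimethylamino)methyl]-2,6-dihydroxy-4-methoxyphenyl}methanone F2. MeI converts this into the brominated trimethylammonium iodide F3 (not isolated), and K2CO3 releases the brominated quinone methide F4 (not isolated), whose precursor no longer has a nucleophilic ring carbon. Capture by 20 gives the bromo-diarylmethane F5. Hydrogenolysis over Pd/C with NaOAc then removes the bromine together with the three benzyl groups and gives 30.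

Step 11. The Lewis acid may also strip the 4'-benzyl ether or a pivalate, or the demethylation may stall if the ketone cannot become coplanar with ring B for chelation. The fallback avoids any ether cleavage; it sets out from ynone 7 and returns at 25. Cycloaddition of 7 with commercial 1-methoxy-1,3-bis(trimethylsilyloxy)buta-1,3-diene (toluene, 90 °C) should give the mixed methyl silyl ketal cycloadduct F6 (not isolated). Cold dilute HCl in THF is expected to remove methanol and both silyl groups from it, giving (2,4-dihydroxy-6-methylphenyl)[4-methoxy-2,6-bis(methoxymethoxy)phenyl]methanone F7; retention of the methoxy group by loss of silanol instead is the open question of this variant. Double benzylation (BnBr, K2CO3, DMF) gives [2,4-bis(benzyloxy)-6-methylphenyl][4-methoxy-2,6-bis(methoxymethoxy)phenyl]methanone F8, and HCl in MeOH removes the MOM groups to reach 25.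

Step 3. The hindered aryllithium may deprotonate the propargylic CH3 of 4 instead of adding to the amide, or the hydroxylamine set free on quench may add to the ynone in conjugate fashion. The fallback sets out from aryllithium 5 and returns at 7. N,N-Dimethylformamide gives the lithium hemiaminalate F9 (not isolated), and dilute acid work-up gives 4-methoxy-2,6-bis(methoxymethoxy)benzaldehyde F10. 1-Propynylmagnesium bromide (THF, 0 °C) adds to give the bromomagnesium alkoxide F11 (not isolated) and, after NH4Cl, racemic 1-[4-methoxy-2,6-bis(methoxymethoxy)phenyl]but-2-yn-1-ol F12. MnO2 (CH2Cl2, rt) oxidises this propargylic benzylic alcohol to 7.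

Further compounds
F1 | step 15 | [2,4-bis(benzyloxy)-6-methylphenyl](3-bromo-2,6-dihydroxy-4-methoxyphenyl)methanone | COc1cc(O)c(C(=O)c2c(C)cc(OCc3ccccc3)cc2OCc2ccccc2)c(O)c1Br
F2 | step 15 | [2,4-bis(benzyloxy)-6-methylphenyl]{3-bromo-5-[(dimethylamino)methyl]-2,6-dihydroxy-4-methoxyphenyl}methanone | COc1c(CN(C)C)c(O)c(C(=O)c2c(C)cc(OCc3ccccc3)cc2OCc2ccccc2)c(O)c1Br
F3 | step 15 | {3-[2,4-bis(benzyloxy)-6-methylbenzoyl]-5-bromo-2,4-dihydroxy-6-methoxyphenyl}-N,N,N-trimethylmethanaminium iodide | COc1c(C[N+](C)(C)C)c(O)c(C(=O)c2c(C)cc(OCc3ccccc3)cc2OCc2ccccc2)c(O)c1Br.[I-]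
F4 | step 15 | 2-[2,4-bis(benzyloxy)-6-methylbenzoyl]-4-bromo-3-hydroxy-5-methoxy-6-methylidenecyclohexa-2,4-dien-1-one | COC1=C(Br)C(O)=C(C(=O)c2c(C)cc(OCc3ccccc3)cc2OCc2ccccc2)C(=O)C1=C
F5 | step 15 | {3-bromo-5-[(3-{4-(benzyloxy)-2-methoxy-6-methylbenzoyl}-2,4-dihydroxy-6-methoxyphenyl)methyl]-2,6-dihydroxy-4-methoxyphenyl}[2,4-bis(benzyloxy)-6-methylphenyl]methanone | COc1c(Br)c(O)c(C(=O)c2c(C)cc(OCc3ccccc3)cc2OCc2ccccc2)c(O)c1Cc1c(OC)cc(O)c(C(=O)c2c(C)cc(OCc3ccccc3)cc2OC)c1O
F6 | step 11 | [6-methoxy-2-methyl-4,6-bis(trimethylsilyloxy)cyclohexa-1,4-dien-1-yl][4-methoxy-2,6-bis(methoxymethoxy)phenyl]methanone (racemic) | COCOc1cc(OC)cc(OCOC)c1C(=O)C1=C(C)CC(O[Si](C)(C)C)=CC1(OC)O[Si](C)(C)C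
F7 | step 11 | (2,4-dihydroxy-6-methylphenyl)[4-methoxy-2,6-bis(methoxymethoxy)phenyl]methanone | COCOc1cc(OC)cc(OCOC)c1C(=O)c1c(C)cc(O)cc1O
F8 | step 11 | [2,4-bis(benzyloxy)-6-methylphenyl][4-methoxy-2,6-bis(methoxymethoxy)phenyl]methanone | COCOc1cc(OC)cc(OCOC)c1C(=O)c1c(C)cc(OCc2ccccc2)cc1OCc1ccccc1
F9 | step 3 | lithium (dimethylamino)[4-methoxy-2,6-bis(methoxymethoxy)phenyl]methanolate (racemic) | CN(C)C(O[Li])c1c(OCOC)cc(OC)cc1OCOC
F10 | step 3 | 4-methoxy-2,6-bis(methoxymethoxy)benzaldehyde | COCOc1cc(OC)cc(OCOC)c1C=O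
F11 | step 3 | bromomagnesium 1-[4-methoxy-2,6-bis(methoxymethoxy)phenyl]but-2-yn-1-olate (racemic) | CC#CC(O[Mg]Br)c1c(OCOC)cc(OC)cc1OCOC
F12 | step 3 | 1-[4-methoxy-2,6-bis(methoxymethoxy)phenyl]but-2-yn-1-ol (racemic) | CC#CC(O)c1c(OCOC)cc(OC)cc1OCOC
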